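No C–O coupling is attempted at the crowded ring A phenol. Ring B is instead assembled on an oxygen that ring A already carries. From C2' to C5', ring B shows the sequence Br–H–Br–H, which maps onto C3–C6 of 3,5-dibromo-2-pyrone. C1' (oxygen-bearing) and C6' (H) are the two carbons of an ethynyl ether. One thermal operation, [4+2] cycloaddition followed by CO2 loss, forms C1'–C2' and C6'–C5', closes ring B and places both bromines. The precursor is the ethynyl ether of fully substituted ring A (two Br, OMe, MOM-protected OH). It is reached from 5-methoxysalicylaldehyde by phenol-directed dibromination and a vinylation/bromination/elimination sequence that uses no organolithium reagent.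

Key step: step 8

Remark: ring A is labelled C1 (aryloxy), C2 (OH), C3 (H), C4 (Br), C5 (OMe), C6 (Br), and ring B C1' (ether carbon), C2' (Br), C3' (H), C4' (Br), C5' (H), C6' (H). The target has no stereocentre, so only the alkene geometry of 13 and the transient racemic centres of 12 and 15 carry stereochemical information.

Step 1
Reactants: 1 coumalic acid (2-oxo-2H-pyran-5-carboxylic acid)
Product: 3 3,5-dibromo-2H-pyran-2-one, via 5-bromo-2H-pyran-2-one 2 (not isolated)
Conditions: NBS (2.5 equiv), Bu4NBr (cat.), CHCl3, 50 °C
Reagents that add atoms: N-bromosuccinimide, O=C1CCC(=O)N1Br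
Why: Hunsdiecker-type bromodecarboxylation replaces the C5 carboxyl group and electrophilic bromination (addition–elimination) takes the nucleophilic C3 position, a combination established for coumalic acid itself.

Step 2
Reactants: 4 2-hydroxy-5-methoxybenzaldehyde
Product: 5 5-methoxy-2-(methoxymethoxy)benzaldehyde
Conditions: NaH, MOMCl, DMF, 0 °C
Reagents that add atoms: chloromethyl methyl ether, COCCl
Why: Williamson-type O-alkylation of the sodium phenoxide with the very reactive chloromethyl ether spares the aldehyde, and the MOM group is chosen because it should withstand peracid, NBS, hot carbonate, KOtBu and prolonged heating yet leave under mild acid at the end.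

Step 3
Reactants: 5 5-methoxy-2-(methoxymethoxy)benzaldehyde
Product: 7 5-methoxy-2-(methoxymethoxy)phenol, via aryl formate 6 (not isolated)
Conditions: mCPBA, CH2Cl2, 0 °C to rt; then K2CO3 (cat.), MeOH, rt
Reagents that add atoms: 3-chloroperoxybenzoic acid, OOC(=O)c1cccc(Cl)c1
Why: Baeyer–Villiger oxidation of an ortho-alkoxybenzaldehyde proceeds with aryl migration because the electron-rich ring migrates better than hydride, as in the conversion of 2,5-dialkoxybenzaldehydes into 2,5-dialkoxyphenols, and the aryl formate falls to base-catalysed methanolysis.

Step 4
Reactants: 7 5-methoxy-2-(methoxymethoxy)phenol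
Product: 9 2,4-dibromo-3-methoxy-6-(methoxymethoxy)phenol, via 4-bromo-5-methoxy-2-(methoxymethoxy)phenol 8 (not isolated)
Conditions: NBS (2.05 equiv), MeCN, −20 °C to rt
Reagents that add atoms: N-bromosuccinimide, O=C1CCC(=O)N1Br
Why: Electrophilic aromatic bromination is steered by the free phenol to its para position and its one open ortho position, both also ortho to the methoxy group (matched resorcinol-type activation), whereas the last C–H is activated only by the MOM ether, and NBS avoids the HBr that would endanger the acetal.

Step 5
Reactants: 9 2,4-dibromo-3-methoxy-6-(methoxymethoxy)phenol, 10 vinyl acetate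
Product: 11 1,3-dibromo-4-(ethenyloxy)-2-methoxy-5-(methoxymethoxy)benzene
Conditions: [Ir(cod)Cl]2 (2 mol %), Na2CO3, toluene, 100 °C
Reagents that add atoms: none
Why: Iridium-catalysed transfer vinylation (addition of the iridium phenoxide across vinyl acetate, then beta-acetate elimination) is an established way from phenols to aryl vinyl ethers under weakly basic conditions that touch neither the aryl bromides nor the MOM ether.

Step 6
Reactants: 11 1,3-dibromo-4-(ethenyloxy)-2-methoxy-5-(methoxymethoxy)benzene
Product: 13 1,3-dibromo-4-{[(Z)-2-bromoethenyl]oxy}-2-methoxy-5-(methoxymethoxy)benzene, via 1,2-dibromoethyl ether 12 (not isolated)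
Conditions: Br2 (1.0 equiv), CH2Cl2, −78 °C; then iPr2NEt, −78 °C to 40 °C
Reagents that add atoms: bromine, BrBr
Why: The enol ether double bond adds bromine far faster than the deactivated, nearly fully substituted arene can react, and amine-induced dehydrobromination of the alpha-bromo ether is the classical entry to 2-bromovinyl ethers with the Z isomer favoured, while any E isomer or 1-bromovinyl regioisomer would converge on the same alkyne in step 7.

Step 7
Reactants: 13 1,3-dibromo-4-{[(Z)-2-bromoethenyl]oxy}-2-methoxy-5-(methoxymethoxy)benzene
Product: 14 1,3-dibromo-4-(ethynyloxy)-2-methoxy-5-(methoxymethoxy)benzene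
Conditions: KOtBu, THF, −40 °C to rt; pH 7 buffer; short plug of basic alumina, used at once as a toluene solution
Reagents that add atoms: none
Why: In the Z isomer the hydrogen on the oxygen-bearing carbon stands anti to bromine, so E2 dehydrobromination with KOtBu, known for bromo enol ethers and bromo enamides, should give the alkyne without organolithium reagents that would exchange with the aryl bromides.

Step 8
Reactants: 14 1,3-dibromo-4-(ethynyloxy)-2-methoxy-5-(methoxymethoxy)benzene, 3 3,5-dibromo-2H-pyran-2-one
Product: 16 1,3-dibromo-4-(2,4-dibromophenoxy)-2-methoxy-5-(methoxymethoxy)benzene, via bridged dienyl lactone 15 (not isolated)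
Conditions: 3 (2 equiv), BHT (cat.), toluene, 110 °C, sealed vessel, slow addition of 14
Reagents that add atoms: none
Why: The polarised triple bond of 14 (HOMO largest at the terminal CH) meets the electron-poor diene C3=C4–C5=C6 of 3 (LUMO largest at C6) in a concerted but asynchronous inverse-demand Diels–Alder reaction, the CH carbon bonding to C6 slightly ahead of the oxygen-bearing carbon bonding to C3. The bridged dienyl lactone 15 cannot persist at this temperature and expels CO2 by cycloreversion, which delivers ring B already aromatic, so neither an oxidant nor an elimination that might expel the aryloxy group is needed. The closest known chemistry is the pyrone–alkyne cycloaddition/decarboxylation route to benzenes together with the cycloadditions of 3,5-dibromo-2-pyrone with enol ethers, and only this particular pair of partners would be new. Ring B closes by an intermolecular [4+2] event that makes C1'–C2' and C6'–C5' together rather than by cyclisation of a chain, and the two bridgehead centres of 15 vanish on aromatisation, so no stereocentre has to be controlled. The selectivity required is regiochemical (2,4- and not 3,5-dibromophenyl ether) and rests on the matched polarity above, the same orientation that places the alkoxy carbon next to C3 in enol ether adducts of this diene. Because the oxygen substituent is an arene, the ketene-forming retro-ene decay of alkyl alkynyl ethers has no hydrogen to draw on, and with both ortho positions of ring A blocked, slow addition to excess 3 should leave oligomerisation as the only serious competitor.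

Step 9
Reactants: 16 1,3-dibromo-4-(2,4-dibromophenoxy)-2-methoxy-5-(methoxymethoxy)benzene
Product: 17 3,5-dibromo-2-(2,4-dibromophenoxy)-4-methoxyphenol (CNP0140065.0)
Conditions: HCl (cat.), MeOH, 50 °C
Reagents that add atoms: none
Why: Acid-catalysed acetal exchange with methanol removes the MOM group as dimethoxymethane, while the diaryl ether, the methyl ether and the four aryl bromides are inert to dilute acid.

Compound list
1 | coumalic acid | O=C1C=CC(C(=O)O)=CO1 | starting material
2 | 5-bromo-2H-pyran-2-one | O=C1C=CC(Br)=CO1 | intermediate (not isolated)
3 | 3,5-dibromo-2H-pyran-2-one | O=C1OC=C(Br)C=C1Br | intermediate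
4 | 2-hydroxy-5-methoxybenzaldehyde | COc1ccc(O)c(C=O)c1 | starting material
5 | 5-methoxy-2-(methoxymethoxy)benzaldehyde | COCOc1ccc(OC)cc1C=O | intermediate
6 | 5-methoxy-2-(methoxymethoxy)phenyl formate | COCOc1ccc(OC)cc1OC=O | intermediate (not isolated)
7 | 5-methoxy-2-(methoxymethoxy)phenol | COCOc1ccc(OC)cc1O | intermediate
8 | 4-bromo-5-methoxy-2-(methoxymethoxy)phenol | COCOc1cc(Br)c(OC)cc1O | intermediate (not isolated)
9 | 2,4-dibromo-3-methoxy-6-(methoxymethoxy)phenol | COCOc1cc(Br)c(OC)c(Br)c1O | intermediate
10 | vinyl acetate | CC(=O)OC=C | starting material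
11 | 1,3-dibromo-4-(ethenyloxy)-2-methoxy-5-(methoxymethoxy)benzene | COCOc1cc(Br)c(OC)c(Br)c1OC=C | intermediate
12 | 1,3-dibromo-4-(1,2-dibromoethoxy)-2-methoxy-5-(methoxymethoxy)benzene, racemic | COCOc1cc(Br)c(OC)c(Br)c1OC(Br)CBr | intermediate (not isolated)
13 | 1,3-dibromo-4-{[(Z)-2-bromoethenyl]oxy}-2-methoxy-5-(methoxymethoxy)benzene | COCOc1cc(Br)c(OC)c(Br)c1O/C=C\Br | intermediate
14 | 1,3-dibromo-4-(ethynyloxy)-2-methoxy-5-(methoxymethoxy)benzene | COCOc1cc(Br)c(OC)c(Br)c1OC#C | intermediate
15 | 4,6-dibromo-8-[2,4-dibromo-3-methoxy-6-(methoxymethoxy)phenoxy]-2-oxabicyclo[2.2.2]octa-5,7-dien-3-one, racemic (one enantiomer drawn) | O=C1O[C@H]2C=C(Oc3c(OCOC)cc(Br)c(OC)c3Br)[C@]1(Br)C=C2Br | intermediate (not isolated)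
16 | 1,3-dibromo-4-(2,4-dibromophenoxy)-2-methoxy-5-(methoxymethoxy)benzene | COCOc1cc(Br)c(OC)c(Br)c1Oc1ccc(Br)cc1Br | intermediate
17 | 3,5-dibromo-2-(2,4-dibromophenoxy)-4-methoxyphenol | COc1c(Br)cc(O)c(Oc2ccc(Br)cc2Br)c1Br | target

Total step count: 9. Longest linear sequence: 8 (steps 2 to 9). Step 1 is a one-step side branch that joins at step 8.

Steps most likely to fail

Step 8. Oligomerisation of the ynol ether may outrun the cycloaddition, which is slowed by the bulk of the di-ortho-substituted aryloxy group next to the C3 bromine. The same clash may erode the orientation of addition. The fallback sets out from phenol 9 and comes back at 16. 1,3-Dibromobenzene is condensed with (IO)2SO4 in H2SO4, with electrophilic attack at its C4, and precipitated with NaCl as bis(2,4-dibromophenyl)iodonium chloride F1. Heating 9 with F1 and NaOH in water/dioxane transfers one 2,4-dibromophenyl group to the phenoxide by ligand coupling at trivalent iodine. This is the standard metal-free arylation for crowded polybrominated diphenyl ethers, and it should give 16 directly with the MOM group intact.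

Step 7. Three processes may spoil this step: slow syn-elimination from the minor E isomer, addition of tert-butoxide to the new triple bond, and hydration or polymerisation during isolation. The fallback sets out from 13 and comes back at 16, so the free alkyne is never handled. Compound 13 serves as an alkyne equivalent and is heated with 3 in mesitylene at about 150 °C. Cycloaddition in the same orientation should give endo,endo-4,6,7-tribromo-8-[2,4-dibromo-3-methoxy-6-(methoxymethoxy)phenoxy]-2-oxabicyclo[2.2.2]oct-5-en-3-one F2. At that temperature F2 loses CO2 to give cis-1,3,5-tribromo-6-[2,4-dibromo-3-methoxy-6-(methoxymethoxy)phenoxy]cyclohexa-1,3-diene F3. After cooling, DBU removes HBr, the allylic bromide being a better nucleofuge than the aryloxide, and ring B aromatises to 16.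

Step 5. The hindered and rather acidic phenol may bind poorly to iridium, so that vinyl transfer stalls or acetyl transfer from vinyl acetate takes over. The fallback sets out from 9 and comes back at 11. Williamson alkylation of 9 with excess 1,2-dibromoethane (K2CO3, MeCN, reflux) gives 1,3-dibromo-4-(2-bromoethoxy)-2-methoxy-5-(methoxymethoxy)benzene F4. E2 elimination with KOtBu in THF at 0 °C then gives vinyl ether 11.

Further compounds
F1 | step 8 | bis(2,4-dibromophenyl)iodonium chloride | [Cl-].Brc1ccc([I+]c2ccc(Br)cc2Br)c(Br)c1
F2 | step 7 | endo,endo-4,6,7-tribromo-8-[2,4-dibromo-3-methoxy-6-(methoxymethoxy)phenoxy]-2-oxabicyclo[2.2.2]oct-5-en-3-one, racemic | O=C1O[C@H]2[C@H](Br)[C@H](Oc3c(OCOC)cc(Br)c(OC)c3Br)[C@]1(Br)C=C2Br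
F3 | step 7 | cis-1,3,5-tribromo-6-[2,4-dibromo-3-methoxy-6-(methoxymethoxy)phenoxy]cyclohexa-1,3-diene, racemic | Br[C@@H]1C=C(Br)C=C(Br)[C@@H]1Oc2c(OCOC)cc(Br)c(OC)c2Br
F4 | step 5 | 1,3-dibromo-4-(2-bromoethoxy)-2-methoxy-5-(methoxymethoxy)benzene | COCOc1cc(Br)c(OC)c(Br)c1OCCBr
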